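(The runs come from a simulation for substances that don't exist, noise included.)

**Examiner:** What in this flask is slow enough to still be moving at 50 min?

**Candidate:** Nothing the readings show. In elm, over-reaction product and uncatalysed product stay flat from 8.00 min to 40.0 min, apart from one low reading of 42.4%. Alder is the asked flask itself, and its target is down to 0.6% at 10.0 min. So I take alder's last two readings as its plateau: over-reaction product 46.3%, uncatalysed product 43.8%.

| flask | substrate | reagent | free catalyst | remark | time |
|---|---|---|---|---|---|
| alder | 1 mM (fed, over 40 s) | 2.5 equiv | 0.77 mol% | the very flask that is asked about, followed so far; the fed solution adds 0.25 times the starting volume |  |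
| elm | 1.5 mM (fed, over 40 s) | 2.5 equiv | 0.77 mol% | run made earlier; the fed solution adds 0.25 times the starting volume |  |
| flask | 1.0 mM (fed, over 40 s) | 2.50 equiv | 0.77 mol% | the fed solution adds 0.25 times the starting volume | 50 min |

| run | time / min | over-reaction product / % | uncatalysed product / % | target / % |
|---|---|---|---|---|
| alder | 0.833 | 18.5 | 37.3 | 13.8 |
| alder | 2.00 | 41.8 | 44.5 | 4.0 |
| alder | 4.00 | 46.7 | 44.0 | 0 |
| alder | 10.0 | 45.9 | 43.6 | 0.6 |
| elm | 8.00 | 49.4 | 43.9 | 0 |
| elm | 20.0 | 49.9 | 43.6 | 0.3 |
| elm | 25.0 | 49.7 | 43.5 | 0.4 |
| elm | 40.0 | 49.7 | 42.4 | 0 |

(scatter of a reading: 0.5 percentage points)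

- how much over-reaction product there is at 50 min, in percent of the substrate charged
- how much uncatalysed product there is at 50 min, in percent of the substrate charged

**Examiner:** Elm holds 1.50 times the substrate, yet its uncatalysed product averages 43.4%. Why no change?

**Candidate:** I take substrate to split between two routes, one with reagent and one with free catalyst. If the catalyst stays mostly free, the rates go as [substrate][reagent] and [substrate][free catalyst], and [substrate] cancels. Alder reads 0.779, and that is the branch ratio: uncatalysed product over the rest of the substrate charged, a selectivity factor that goes as [reagent]/[free catalyst]. Elm reads 0.767, and elm's reagent and free catalyst charges grew together, so their ratio is alder's.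

**Examiner:** Alder's balance misses 9.90%, elm's 6.85%. Is that a weak spot?

**Candidate:** Elm's gain appears in over-reaction product while uncatalysed product holds, so I count the missing part on the catalysed side. Reagent also falls during a run, so the ratio is an average.

The forecast says 46.3% of over-reaction product and 43.6% of uncatalysed product, since “no meaningful drift is expected”.

The flask gives 46.2% of over-reaction product and 44.0% of uncatalysed product.

    substrate + free catalyst ⇌ free catalyst + open intermediate (K = 1.50, k = 8270 M⁻¹ s⁻¹)
    free catalyst + open intermediate ⇌ catalyst intermediate (K = 7660 M⁻¹, k = 16100 M⁻¹ s⁻¹)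
    reagent + catalyst intermediate → free catalyst + target (k = 69000 M⁻¹ s⁻¹)
    substrate + reagent → uncatalysed product (k = 19.7 M⁻¹ s⁻¹)
    reagent + target → over-reaction product (k = 33.6 M⁻¹ s⁻¹)
    open intermediate → side product (k = 0.0212 s⁻¹)

The result puts the branch ratio of this flask at 0.786, beside the 0.779 read from alder, and free catalyst stands at 98.8% of the catalyst charged at 0.667 min. The uncatalysed conversion is the main reason over-reaction product stops where it does in this flask: the flask without it gives 82.3%, not 46.2%.

For the neighbour with 4.20 equiv of reagent and its free catalyst charge held, the ratio scales to 1.31, which means 56.7% of uncatalysed product. That neighbour gives 59.4%.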